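**Plan**
- Retrosynthesis: the five benzylic C–O bonds (four benzyl ethers, one O3 auxiliary ether) are restored first; then C4–C4a and C2–C3 are cut together, then O1–C2, then the side chain at its 1,1-diarylethene stage.
- The double cut is possible because C4a=C8a–O1–C2 is a latent cationic 2-oxadiene: ring A is a phloroglucinol (C4a ortho/para to three oxygens) and C2 carries the 4-oxygenated ring B. C3(O)–C4(=O) is a glycolate unit, i.e. a 2-oxygenated ketene acetal.
- O1 is para to the C6 side chain, so the ring A precursor has two equivalent carbons ortho to O1 and ring closure has only one outcome.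
- Forward: phloroacetophenone supplies ring A and the side-chain CH–CH3; ring D (the side-chain aryl) is added to the acetyl carbon; ring B arrives as an N,O-acetal on O1; ring C is closed in the penultimate step; one hydrogenolysis frees all phenols and O3.
- Stereochemistry: the side-chain centre comes from an iridium-catalysed asymmetric alkene hydrogenation; C3 from an (R,R)-hydrobenzoin unit built into the ketene acetal (it then serves as the O3 protecting group); C2 from the relative topicity of the same step.

Key step: step 11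

Remark: the N,O-acetal carbon of 11 and 12, the carbinol carbon of 5 and C4 of ketal 19 form without control; all are made planar or lost later, so their SMILES carry no descriptor.

**Step 1**
Reactants: 1 2,4,6-trihydroxyacetophenone
Product: 2 1-[2,6-dihydroxy-4-(methoxymethoxy)phenyl]ethanone
Conditions: MOMCl (1.05 equiv), K2CO3, acetone, 0 °C → rt
Reagents that add atoms: chloromethyl methyl ether, COCCl
Why: Williamson O-alkylation; the 4-hydroxyl is the most acidic phenol and the only one not hydrogen-bonded to the acetyl carbonyl, so one equivalent of MOMCl should react mainly there.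

**Step 2**
Reactants: 2 1-[2,6-dihydroxy-4-(methoxymethoxy)phenyl]ethanone
Product: 3 1-[2,6-bis(benzyloxy)-4-(methoxymethoxy)phenyl]ethanone
Conditions: BnBr (2.5 equiv), K2CO3, DMF, 70 °C
Reagents that add atoms: benzyl bromide, BrCc1ccccc1
Why: Williamson etherification of the two chelated ortho hydroxyls needs forcing carbonate/DMF conditions, which the base-stable MOM ether tolerates.

**Step 3**
Reactants: 3 1-[2,6-bis(benzyloxy)-4-(methoxymethoxy)phenyl]ethanone; 4 4-(benzyloxy)phenylmagnesium bromide (purchased THF solution)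
Product: 5 1-[2,6-bis(benzyloxy)-4-(methoxymethoxy)phenyl]-1-[4-(benzyloxy)phenyl]ethanol (racemic)
Conditions: 4 (1.5 equiv), anhydrous CeCl3, THF, −78 → 0 °C; aq. NH4Cl
Reagents that add atoms: none
Why: CeCl3-promoted Grignard 1,2-addition suppresses enolisation of the hindered di-ortho-alkoxy acetophenone; the carbinol carbon forms racemic and is flattened again in step 4.

**Step 4**
Reactants: 5 tertiary carbinol
Product: 6 1,3-bis(benzyloxy)-2-{1-[4-(benzyloxy)phenyl]ethenyl}-5-(methoxymethoxy)benzene
Conditions: PPTS (cat.), toluene, 4 Å MS, 60 °C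
Reagents that add atoms: none
Why: acid-catalysed E1 dehydration of a tertiary, doubly benzylic carbinol that can lose a proton only from the methyl group, under conditions mild enough to keep the aryl MOM ether.

**Step 5**
Reactants: 6 1,1-diarylethene
Product: 7 1,3-bis(benzyloxy)-2-{(1R)-1-[4-(benzyloxy)phenyl]ethyl}-5-(methoxymethoxy)benzene
Conditions: [Ir(cod)((S)-tBu-PHOX)][B(3,5-(CF3)2C6H3)4] (2 mol %), H2 (50 bar), CH2Cl2, rt
Reagents that add atoms: none
Why: iridium-catalysed asymmetric hydrogenation of a 1,1-diarylethene with a phosphine-oxazoline ligand; the twisted 2,6-dioxygenated ring A and the flat para-substituted ring D differ enough sterically for the catalyst to select one alkene face, and the ligand antipode that gives the R centre is the one used.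

**Step 6**
Reactants: 7 MOM ether
Product: 8 3,5-bis(benzyloxy)-4-{(1R)-1-[4-(benzyloxy)phenyl]ethyl}phenol
Conditions: conc. HCl (cat.), MeOH/THF, 40 °C
Reagents that add atoms: none
Why: acid-catalysed acetal exchange with methanol removes the aryl MOM ether, while the benzyl ethers and the diarylmethine centre are inert to dilute acid at this temperature.

**Step 7**
Reactants: 9 4-(benzyloxy)benzaldehyde; 10 1H-benzotriazole
Product: 11 1-{[4-(benzyloxy)phenyl](chloro)methyl}-1H-benzotriazole (racemic)
Conditions: SOCl2, CH2Cl2, 0 °C → rt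
Reagents that add atoms: thionyl chloride, O=S(Cl)Cl
Why: benzotriazole–aldehyde condensation to the hemiaminal, whose hydroxyl SOCl2 exchanges for chloride (deoxychlorination), gives the alpha-chloroalkyl benzotriazole.

**Step 8**
Reactants: 8 phenol; 11 alpha-chloroalkyl benzotriazole
Product: 12 1-{[3,5-bis(benzyloxy)-4-{(1R)-1-[4-(benzyloxy)phenyl]ethyl}phenoxy][4-(benzyloxy)phenyl]methyl}-1H-benzotriazole (both configurations at the acetal carbon)
Conditions: NaH, THF, 0 °C; then 11, 0 °C → rt
Reagents that add atoms: none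
Why: Williamson-type O-alkylation of the phenoxide by the readily ionised alpha-chloroalkyl benzotriazole gives the N,O-acetal; its acetal carbon forms in both configurations, which does not matter because it becomes planar in step 11.

**Step 9**
Reactants: 13 (1R,2R)-1,2-diphenylethane-1,2-diol ((R,R)-hydrobenzoin); 14 tert-butyl bromoacetate
Product: 16 (5R,6R)-5,6-diphenyl-1,4-dioxan-2-one, via hydroxy ester 15 (not isolated)
Conditions: NaH (1.0 equiv), THF, 0 °C, then 14; then p-TsOH·H2O (cat.), toluene, 80 °C
Reagents that add atoms: none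
Why: Williamson mono-O-alkylation of the C2-symmetric diol (both hydroxyls are equivalent) followed by acid-catalysed lactonisation with loss of isobutene gives the glycolate dioxanone without touching the two carbinol stereocentres.

**Step 10**
Reactants: 16 (5R,6R)-5,6-diphenyl-1,4-dioxan-2-one
Product: 18 (2R,3R)-5-methoxy-2,3-diphenyl-2,3-dihydro-1,4-dioxine, via lactonium tetrafluoroborate 17 (not isolated)
Conditions: Me3OBF4, CH2Cl2, 0 °C → rt; then i-Pr2NEt, −78 → 0 °C; filtered through basic alumina and used at once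
Reagents that add atoms: trimethyloxonium tetrafluoroborate, C[O+](C)C.F[B-](F)(F)F
Why: O-methylation of the lactone carbonyl by the oxonium salt and deprotonation of the resulting dialkoxycarbenium ion at C3 by a hindered amine is the classical lactonium route to cyclic ketene acetals and leaves the stereocentres untouched.

**Step 11**
Reactants: 12 N,O-acetal; 18 (2R,3R)-5-methoxy-2,3-diphenyl-2,3-dihydro-1,4-dioxine
Product: 20 (2R,3R)-5,7-bis(benzyloxy)-2-[4-(benzyloxy)phenyl]-6-{(1R)-1-[4-(benzyloxy)phenyl]ethyl}-3-[(1R,2R)-2-hydroxy-1,2-diphenylethoxy]-2,3-dihydro-4H-chromen-4-one, via C4 methyl ketal 19 (not isolated)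
Conditions: 18 (2 equiv), BF3·OEt2 (1.2 equiv), 2,6-di-tert-butyl-4-methylpyridine, 4 Å MS, CH2Cl2, −78 → −20 °C; then 1 M HCl, THF, rt
Reagents that add atoms: water, O
Why: Proposed new method: BF3 removes benzotriazolide from 12 to give the E-configured O-aryl oxocarbenium ion, a cationic 2-oxadiene (C4a=C8a–O1=C2); C6 of ketene acetal 18 adds to C2, the 2-methoxy-1,4-dioxan-2-ylium ion so formed (future C4) is trapped by the ring A carbon ortho to O1, proton loss gives ketal 19 (C4 configuration irrelevant), and aqueous acid unmasks the C4 ketone. The closest known reactions are the oxa-Povarov reaction (formal [4+2] of aryl oxocarbenium ions with alkenes to chromans) and the Lewis acid addition of ketene acetals to acetals; a 2-oxygenated ketene acetal has not been used there, but it should be a better nucleophile toward C2 than a styrene, and its dialkoxycarbenium ion is a Hoesch-type acylating agent well matched to a phloroglucinol ether ring. Ring C closes by a 6-exo-trig Friedel–Crafts attack of the arene on the carbenium carbon. C3 is set by the auxiliary, since in the half-chair of 18 with both phenyls pseudo-equatorial C6 should be attacked along the axial, chair-like trajectory on the face anti to the C2 phenyl, which for the (2R,3R)-dioxene leads to 3R; C2 is set relative to C3 by an exo-type approach that keeps ring B away from the dioxene ring, giving the 2,3-trans (2R) arrangement. The step needs ionisation on the benzotriazole side only, capture of the cation by 18 and not by ring A of a second molecule, and a single site of ring closure; benzotriazolide is the better leaving group, 18 is used in excess at low temperature with a hindered pyridine to take up the proton, and the two carbons ortho to O1 are equivalent because O1 is para to the side chain. The remote diarylmethine centre has no pathway to epimerise under these conditions.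

**Step 12**
Reactants: 20 protected dihydroflavonol
Product: 21 (2R,3R)-3,5,7-trihydroxy-2-(4-hydroxyphenyl)-6-[(1R)-1-(4-hydroxyphenyl)ethyl]-2,3-dihydro-4H-chromen-4-one
Conditions: H2 (1 atm), Pd(OH)2/C, EtOAc/MeOH, rt
Reagents that add atoms: none
Why: heterogeneous palladium-catalysed hydrogenolysis cleaves the four O-benzyl ethers and the benzylic C–O bond of the 2-hydroxy-1,2-diphenylethyl ether in one operation, as is routine for benzylated dihydroflavonols, while the ring C2–O1 bond, the hydrogen-bonded ketone and the three stereocentres should be left alone.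

**Compound list**
1 | 2,4,6-trihydroxyacetophenone | CC(=O)c1c(O)cc(O)cc1O | starting material
2 | 1-[2,6-dihydroxy-4-(methoxymethoxy)phenyl]ethanone | CC(=O)c1c(O)cc(OCOC)cc1O | intermediate
3 | 1-[2,6-bis(benzyloxy)-4-(methoxymethoxy)phenyl]ethanone | CC(=O)c1c(OCc2ccccc2)cc(OCOC)cc1OCc1ccccc1 | intermediate
4 | 4-(benzyloxy)phenylmagnesium bromide | Br[Mg]c1ccc(OCc2ccccc2)cc1 | starting material
5 | 1-[2,6-bis(benzyloxy)-4-(methoxymethoxy)phenyl]-1-[4-(benzyloxy)phenyl]ethanol (racemic) | CC(O)(c1ccc(OCc2ccccc2)cc1)c1c(OCc2ccccc2)cc(OCOC)cc1OCc1ccccc1 | intermediate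
6 | 1,3-bis(benzyloxy)-2-{1-[4-(benzyloxy)phenyl]ethenyl}-5-(methoxymethoxy)benzene | C=C(c1ccc(OCc2ccccc2)cc1)c1c(OCc2ccccc2)cc(OCOC)cc1OCc1ccccc1 | intermediate
7 | 1,3-bis(benzyloxy)-2-{(1R)-1-[4-(benzyloxy)phenyl]ethyl}-5-(methoxymethoxy)benzene | C[C@H](c1ccc(OCc2ccccc2)cc1)c1c(OCc2ccccc2)cc(OCOC)cc1OCc1ccccc1 | intermediate
8 | 3,5-bis(benzyloxy)-4-{(1R)-1-[4-(benzyloxy)phenyl]ethyl}phenol | C[C@H](c1ccc(OCc2ccccc2)cc1)c1c(OCc2ccccc2)cc(O)cc1OCc1ccccc1 | intermediate
9 | 4-(benzyloxy)benzaldehyde | O=Cc1ccc(OCc2ccccc2)cc1 | starting material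
10 | 1H-benzotriazole | c1ccc2[nH]nnc2c1 | starting material
11 | 1-{[4-(benzyloxy)phenyl](chloro)methyl}-1H-benzotriazole (racemic) | ClC(c1ccc(OCc2ccccc2)cc1)n1nnc2ccccc12 | intermediate
12 | 1-{[3,5-bis(benzyloxy)-4-{(1R)-1-[4-(benzyloxy)phenyl]ethyl}phenoxy][4-(benzyloxy)phenyl]methyl}-1H-benzotriazole (both configurations at the acetal carbon) | C[C@H](c1ccc(OCc2ccccc2)cc1)c1c(OCc2ccccc2)cc(OC(c2ccc(OCc3ccccc3)cc2)n2nnc3ccccc23)cc1OCc1ccccc1 | intermediate
13 | (1R,2R)-1,2-diphenylethane-1,2-diol | O[C@H](c1ccccc1)[C@H](O)c1ccccc1 | starting material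
14 | tert-butyl bromoacetate | CC(C)(C)OC(=O)CBr | starting material
15 | tert-butyl 2-[(1R,2R)-2-hydroxy-1,2-diphenylethoxy]acetate | CC(C)(C)OC(=O)CO[C@H](c1ccccc1)[C@H](O)c1ccccc1 | intermediate
16 | (5R,6R)-5,6-diphenyl-1,4-dioxan-2-one | O=C1CO[C@H](c2ccccc2)[C@@H](c2ccccc2)O1 | intermediate
17 | (5R,6R)-2-methoxy-5,6-diphenyl-1,4-dioxan-2-ylium tetrafluoroborate | CO[C+]1CO[C@H](c2ccccc2)[C@@H](c2ccccc2)O1.F[B-](F)(F)F | intermediate
18 | (2R,3R)-5-methoxy-2,3-diphenyl-2,3-dihydro-1,4-dioxine | COC1=CO[C@H](c2ccccc2)[C@@H](c2ccccc2)O1 | intermediate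
19 | C4 methyl ketal of 20 in which the auxiliary oxygen is still bound to C4, closing a 1,4-dioxane ring across C3–C4 (2R,3R; auxiliary carbons R,R; side chain R; C4 not assigned) | C[C@H](c1ccc(OCc2ccccc2)cc1)c1c(OCc2ccccc2)cc2c(c1OCc1ccccc1)C1(OC)O[C@H](c3ccccc3)[C@@H](c3ccccc3)O[C@@H]1[C@@H](c1ccc(OCc3ccccc3)cc1)O2 | intermediate
20 | (2R,3R)-5,7-bis(benzyloxy)-2-[4-(benzyloxy)phenyl]-6-{(1R)-1-[4-(benzyloxy)phenyl]ethyl}-3-[(1R,2R)-2-hydroxy-1,2-diphenylethoxy]-2,3-dihydro-4H-chromen-4-one | C[C@H](c1ccc(OCc2ccccc2)cc1)c1c(OCc2ccccc2)cc2c(c1OCc1ccccc1)C(=O)[C@H](O[C@H](c1ccccc1)[C@H](O)c1ccccc1)[C@@H](c1ccc(OCc3ccccc3)cc1)O2 | intermediate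
21 | (2R,3R)-3,5,7-trihydroxy-2-(4-hydroxyphenyl)-6-[(1R)-1-(4-hydroxyphenyl)ethyl]-2,3-dihydro-4H-chromen-4-one | C[C@H](c1ccc(O)cc1)c1c(O)cc2c(c1O)C(=O)[C@H](O)[C@@H](c1ccc(O)cc1)O2 | target

**Count**
Total steps: 12. Longest linear sequence: 9 steps (steps 1–6, 8, 11, 12).

**Steps most likely to fail**

Step 11. The dialkoxycarbenium ion may be intercepted before ring closure (demethylation to a lactone, or heterolysis of a benzylic C–O bond of the auxiliary). The ketene acetal may also oligomerise under the Lewis acid, or the facial and exo/endo selectivity may be poor. The fallback makes the same two bonds one after the other by known reactions; it sets out from 16 and 12 and returns at 20. Lactone 16 is silylated (TBSOTf, Et3N, CH2Cl2, 0 °C) to the tert-butyldimethylsilyl ketene acetal F1. Mukaiyama-type addition of it to the oxocarbenium ion from 12 (BF3·OEt2, CH2Cl2, −78 °C) should give the C3-substituted dioxanone F2 under the same facial model. The lactone is opened with LiOH/H2O2 (THF/H2O, 0 °C) to the hydroxy acid F3. Intramolecular Friedel–Crafts acylation of ring A (TFAA, CH2Cl2, 0 °C; then NaHCO3/MeOH to cleave the trifluoroacetate on the auxiliary hydroxyl) closes ring C to 20.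

Step 10. The lactonium salt may collapse by dealkylation (benzylic C–O cleavage, or methyl transfer to the amine) before it is deprotonated. The fallback avoids the salt; it sets out from 13 and returns at 18. Acid-catalysed acetal exchange of 13 with 1,1,2,2-tetramethoxyethane (CSA, toluene, methanol distilled off) should give the 2,3-dimethoxy-1,4-dioxane F4. Elimination of one methanol (TMSOTf, i-Pr2NEt, CH2Cl2, −20 °C) gives 18; F4 is C2-symmetric, so either direction of elimination gives the same product.

Step 5. The hindered alkene may be reduced slowly, or the catalyst may discriminate the two faces poorly. The fallback replaces asymmetric catalysis by resolution; it sets out from 6 and returns at 7. Hydrogenation over an achiral catalyst ([Ir(cod)(PCy3)(py)]PF6, H2, CH2Cl2) gives the racemic alkane F5. Preparative chromatography on a chiral stationary phase separates it into 7 and the S enantiomer F6, which is discarded.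

**Further compounds**
F1 | step 11 | tert-butyl{[(2R,3R)-2,3-diphenyl-2,3-dihydro-1,4-dioxin-5-yl]oxy}dimethylsilane | CC(C)(C)[Si](C)(C)OC1=CO[C@H](c2ccccc2)[C@@H](c2ccccc2)O1
F2 | step 11 | (3R,5R,6R)-3-[(R)-[3,5-bis(benzyloxy)-4-{(1R)-1-[4-(benzyloxy)phenyl]ethyl}phenoxy][4-(benzyloxy)phenyl]methyl]-5,6-diphenyl-1,4-dioxan-2-one | C[C@H](c1ccc(OCc2ccccc2)cc1)c1c(OCc2ccccc2)cc(O[C@H](c2ccc(OCc3ccccc3)cc2)[C@H]2O[C@H](c3ccccc3)[C@@H](c3ccccc3)OC2=O)cc1OCc1ccccc1
F3 | step 11 | (2R,3R)-3-[3,5-bis(benzyloxy)-4-{(1R)-1-[4-(benzyloxy)phenyl]ethyl}phenoxy]-3-[4-(benzyloxy)phenyl]-2-[(1R,2R)-2-hydroxy-1,2-diphenylethoxy]propanoic acid | C[C@H](c1ccc(OCc2ccccc2)cc1)c1c(OCc2ccccc2)cc(O[C@H](c2ccc(OCc3ccccc3)cc2)[C@@H](O[C@H](c3ccccc3)[C@H](O)c3ccccc3)C(=O)O)cc1OCc1ccccc1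
F4 | step 10 | (2R,3R)-5,6-dimethoxy-2,3-diphenyl-1,4-dioxane (acetal carbons not assigned) | COC1O[C@H](c2ccccc2)[C@@H](c2ccccc2)OC1OC
F5 | step 5 | racemic 1,3-bis(benzyloxy)-2-{1-[4-(benzyloxy)phenyl]ethyl}-5-(methoxymethoxy)benzene | CC(c1ccc(OCc2ccccc2)cc1)c1c(OCc2ccccc2)cc(OCOC)cc1OCc1ccccc1
F6 | step 5 | 1,3-bis(benzyloxy)-2-{(1S)-1-[4-(benzyloxy)phenyl]ethyl}-5-(methoxymethoxy)benzene | C[C@@H](c1ccc(OCc2ccccc2)cc1)c1c(OCc2ccccc2)cc(OCOC)cc1OCc1ccccc1
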